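# Total synthesis proposal for scolopendrine (21)

## Analysis of the target

Scolopendrine (21) is a quinolin-2(1H)-one. Ring A is the pyridone (N1–H, C2=O, C3–OMe, C4–H) and ring B is the fused benzene ring (C4a, C5 to C8, C8a). Ring B is unsubstituted at C5 and C6, carries a 4-hydroxy-3-methoxybenzyl group on C7 and a hydrogen sulfate ester on the oxygen of C8, so C7, C8, C8a and N1 form an unbroken row of substituted atoms. The molecule is achiral, with no stereocentre and no configurable double bond, so any stereocentre created on the way is transient and only has to disappear cleanly. The aryl hydrogen sulfate is the delicate group: it is a strong acid, it is solvolysed by acid and heat, and it makes every compound that carries it a polar salt, so it must come late. The guaiacol hydroxyl would compete for any sulfating agent, the lactam has to be masked or tolerated, and the doubly benzylic CH2 rules out harsh oxidants. The real difficulty is positional. Oxygen must sit on C8 beside the nitrogen-bearing C8a, with the benzyl group next to it on C7, and aniline-based quinolone syntheses could reach this pattern only from a contiguously tetrasubstituted benzene. The strategy reads C5–C6–C7–C8, with oxygen on C8 and benzyl on C7, as a 3-benzylfuran whose ring oxygen stays on one α-carbon. It reads the shared C4a–C8a bond as the formal triple bond of a 2,3-pyridyne that already carries the C2 oxygen and the C3 methoxy group of ring A.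

## Retrosynthetic reasoning

**21 ⇒ 20 ⇒ 19 (two O–CH2Ph bonds).** The last operation is deprotection. Restoring the two benzyl groups leads from 21, through its sodium salt 20, to the dibenzylated sulfate salt 19. One kind of protecting group does two jobs. On ring A it holds the lactam as an aromatic 2-benzyloxyquinoline, which the aryne chemistry needs, and on the guaiacol ring it blocks the competing phenol. The forward step must cleave both C–O bonds without touching the S–O ester, the diarylmethane or the quinolone ring, and then exchange sodium for a proton.

**19 ⇒ 17 (O–S bond).** Cutting the sulfate ester gives the quinolin-8-ol 17, which has exactly one free hydroxyl. The chemoselectivity problem of the target (two phenolic oxygens, one sulfated) is therefore solved by the order of events. The forward step has to sulfate a hindered hydroxyl flanked by the C7 benzyl group and the ring nitrogen.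

**17 ⇒ 16 (C5–O bond re-formed).** The phenol is traced to its isomer, the oxygen-bridged 5,8-epoxy-5,8-dihydroquinoline 16. No atoms change, and the oxygen on C8 is recognised as one end of an ether bridge. The forward isomerisation must break C5–O and keep C8–O. The substituents favour this, because a cation at C5 is allylic with its far end on the benzyl-bearing C7 and keeps positive charge off nitrogen.

**16 ⇒ 15 + 14 (C8–C8a and C4a–C5).** Both bonds between ring A and the four-carbon unit are cut at once in a retro-Diels–Alder sense. This is the most simplifying cut available. It separates an intact pyridine, as the pyridyne 15, from an intact furan 14, and each fragment carries its substituents in positions that are easy to fill on a simple heteroarene. The forward step has to orient the unsymmetrical diene on the unsymmetrical aryne. Pyridyne 15 is released under mild, base-free conditions from the ortho-silyl triflate 10.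

**10 ⇒ 9 ⇒ 8 ⇒ 7 ⇒ 6 (O–S, C–Si).** The triflate is removed to give the pyridinolate 9. Its C2–Si bond is traced, by an O→C silyl shift through the carbanion 8, to the silyl ether 7 of the bromopyridinol 6. The silicon is delivered intramolecularly to the carbon that bore the halogen, so its position is never in doubt.

**6 ⇒ 5 ⇒ 2 ⇒ 1 (C2–Br, C3–O, C6–O of the pyridine).** The bromine is removed to give the pyridinol 5, in which hydroxyl and methoxy both direct an electrophile to that carbon. The hydroxyl is traced to the bromide of 2, and the benzyl ether to the activated chloride of the commercial pyridine 1. The two halogens of 1 have orthogonal reactivity (addition–elimination against metal exchange), so no selectivity problem arises.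

**14 ⇒ 12 + 13, 12 ⇒ 11 (CH2–furan C3).** The diarylmethane-type bond is cut next to the furan. This gives a benzylic electrophile 12, made from the commercial alcohol 11, and the commercial boronic acid 13. The cut fixes the 3-substitution of the furan from the outset, which electrophilic substitution of a furan could not do.

## Alternatives that were turned down

**Alternative 1:** The disconnection is N1–C8a, with ring A traced to a ring-contracted ketone. The oxime A2 of a 2,2-dimethoxyindan-1-one, once activated on oxygen, would undergo Beckmann rearrangement with migration of the aryl carbon to nitrogen to give the 3,3-dimethoxy-3,4-dihydroquinolin-2(1H)-one A1. β-Elimination of one methoxy group would then create the C3=C4 bond of the 3-methoxyquinolone.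

- In its favour: every ring B position is fixed in the indanone, so no regioisomer can arise, and the ketal supplies the C3 oxidation level without an oxidant. On positional certainty it is stronger than the chosen route.
- Against it: the oxime carbon of A2 lies between a quaternary ketal carbon and a peri acyloxy group. Oxime formation is therefore hindered, and the geometry needed (leaving group anti to the aryl carbon, hence syn to the ketal) is not under control.
- The ketal carbon is also an excellent cationic leaving fragment, so Beckmann fragmentation to a nitrile and a dialkoxycarbenium ion competes directly. Indanone oximes are reluctant substrates in any case, because the nitrilium-like transition state is strained within the forming six-membered ring.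
- The contiguously substituted indanone needs a long linear build-up, and a pivalate has to be exchanged before sulfation.

The chosen route accepts a regiochemical risk in one step. In return it assembles the skeleton from two short fragments and uses a single protecting group.

**Alternative 2:** The disconnection removes C3 of the quinoline and leads back to the 6-benzyl-7-oxygenated indole A4. Dibromocarbene A5, generated under basic conditions, would cyclopropanate the indole C2=C3 bond. Opening of the adduct with loss of bromide (Ciamician–Dennstedt ring expansion) would give the 3-bromoquinoline A3.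

- In its favour: ring B substitution is again unambiguous, 7-substituted indoles are accessible by the Bartoli reaction, and the inserted carbon arrives with a halogen handle exactly at C3.
- Against it: the carbene has other reaction channels on A4 (attack at C3 with formylation-type outcomes, N–H insertion, attack on the electron-rich guaiacyl ring), so the key step is intrinsically unselective.
- A3 is still far from the target. Bromide must become methoxy, the nitrogen must be oxidised and the oxygen transposed to C2, and the acetal must be removed before sulfation. That makes about four redox or functional-group adjustments after the key step.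

In the chosen route the C2 and C3 oxygens are present from the first step, and only three steps follow the key step.

**Alternative 3:** The disconnection cuts C4–C4a and N1–C8a, so that ring A is built onto the 3-alkoxyaryne A8 from N,2-dimethoxyacrylamide A7. Under palladium catalysis with a stoichiometric copper oxidant, A7 is metalated at nitrogen and at its terminal vinylic carbon, A8 inserts, and reductive elimination closes the quinolin-2-one A6.

- In its favour: it is convergent and delivers C2=O and C3–OMe at the correct oxidation level in one step. The strong polarisation of a 3-alkoxyaryne should send the carbon ligand to the remote aryne carbon (C4a) and leave nitrogen for C8a. On regiocontrol it is probably stronger than the chosen cycloaddition.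
- Against it: C–N reductive elimination has to occur at the carbon flanked by the acetal oxygen and gives a product with N–OMe and the C8 oxygen crowded together.
- A7 is an enol ether acrylamide, prone to hydrolysis and polymerisation under hot, oxidising, fluoride-containing conditions.
- The precursor of A8 is a benzene with four contiguous substituents and needs about as many steps as the whole pyridine branch here.
- N–O cleavage and acetal removal are added to the endgame.

The chosen strategy offers instead a metal-free, oxidant-free key step at room temperature, fragments drawn from catalogue heteroarenes, delivery of the C8 oxygen by the furan itself, and one global deprotection.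

Key step: step 8

Assumption: the target is taken as the free hydrogen sulfate as drawn. It is generated cold in the last operation and is best stored as its sodium salt 20. Cycloadduct 16 is racemic, and its two stereocentres are erased in step 9.

## Route

Step 1
Reactants: 1 5-bromo-2-chloro-3-methoxypyridine
Product: 2 2-(benzyloxy)-5-bromo-3-methoxypyridine
Conditions: BnOH, KOt-Bu, 1,4-dioxane, 90 °C
Reagents that add atoms: benzyl alcohol, OCc1ccccc1
Why: Nucleophilic aromatic substitution by addition–elimination; only the C2 chloride is activated by the ring nitrogen, while the C5 bromide sits in a β-position and is inert to alkoxide, so the benzyl ether that masks the future lactam is installed chemoselectively.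

Step 2
Reactants: 2 2-(benzyloxy)-5-bromo-3-methoxypyridine
Product: 5 6-(benzyloxy)-5-methoxypyridin-3-ol, via pyridin-3-yllithium 3 (not isolated), via lithium aryltriisopropoxyborate 4 (not isolated)
Conditions: B(Oi-Pr)3, n-BuLi, THF/toluene, −78 °C; then AcOH, 30% aq. H2O2, 0 °C → rt
Reagents that add atoms: hydrogen peroxide, OO (hydroxyl oxygen of 5); n-butyllithium, [Li]CCCC (lithium of 3 and 4); triisopropyl borate, CC(C)OB(OC(C)C)OC(C)C (boron and alkoxides of 4)
Why: Bromine–lithium exchange with in situ borate trapping, followed by peroxide oxidation (1,2-shift of the aryl group from boron to oxygen), is the standard halide-to-phenol exchange. Having the borate present from the start keeps the lifetime of 3 short, so deprotonation of the O-benzyl CH2 cannot compete, and acetic acid buffering spares the electron-rich pyridinol from basic peroxide.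

Step 3
Reactants: 5 6-(benzyloxy)-5-methoxypyridin-3-ol
Product: 6 6-(benzyloxy)-2-bromo-5-methoxypyridin-3-ol
Conditions: NBS (1.0 equiv), MeCN, −10 °C → 0 °C, dark
Reagents that add atoms: N-bromosuccinimide, O=C1CCC(=O)N1Br
Why: Electrophilic aromatic bromination; C2 is ortho to the hydroxyl, para to the methoxy group and the usual halogenation site of pyridin-3-ols, whereas C4 is wedged between two substituents. One equivalent of reagent at low temperature limits dibromination and oxidation.

Step 4
Reactants: 6 6-(benzyloxy)-2-bromo-5-methoxypyridin-3-ol
Product: 7 2-(benzyloxy)-6-bromo-3-methoxy-5-[(trimethylsilyl)oxy]pyridine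
Conditions: HMDS, THF, 65 °C; concentrate
Reagents that add atoms: hexamethyldisilazane, C[Si](C)(C)N[Si](C)(C)C
Why: O-silylation of a phenol-type hydroxyl with the disilazane gives only a volatile by-product, so 7 is obtained by evaporation and used without an aqueous work-up that would hydrolyse it.

Step 5
Reactants: 7 2-(benzyloxy)-6-bromo-3-methoxy-5-[(trimethylsilyl)oxy]pyridine
Product: 10 6-(benzyloxy)-5-methoxy-2-(trimethylsilyl)pyridin-3-yl trifluoromethanesulfonate, via 2-lithiopyridine 8 (not isolated), via lithium 2-silylpyridin-3-olate 9 (not isolated)
Conditions: n-BuLi, THF, −78 °C; then Tf2O, −78 °C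
Reagents that add atoms: trifluoromethanesulfonic anhydride, O=S(=O)(OS(=O)(=O)C(F)(F)F)C(F)(F)F; n-butyllithium, [Li]CCCC (lithium of 8 and 9)
Why: Bromine–lithium exchange at C2 gives 8, whose carbanion attacks the neighbouring silyl ether in a retro-Brook 1,3 O→C shift driven by formation of the oxyanion 9. Triflation of 9 in the same flask is the standard entry to ortho-silylaryl triflates from ortho-bromophenols. Work-up is kept cold and neutral because C2-silylpyridines protodesilylate easily.

Step 6
Reactants: 11 [4-(benzyloxy)-3-methoxyphenyl]methanol
Product: 12 1-(benzyloxy)-4-(chloromethyl)-2-methoxybenzene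
Conditions: SOCl2, CH2Cl2, 0 °C
Reagents that add atoms: thionyl chloride, O=S(Cl)Cl
Why: Chlorodehydroxylation of an electron-rich benzylic alcohol through its chlorosulfite; the by-products are gases, so the solvolysis-prone chloride is used crude without chromatography.

Step 7
Reactants: 12 1-(benzyloxy)-4-(chloromethyl)-2-methoxybenzene; 13 furan-3-ylboronic acid
Product: 14 3-[4-(benzyloxy)-3-methoxybenzyl]furan
Conditions: Pd(OAc)2 (2 mol %), PPh3 (4 mol %), K3PO4, toluene, 80 °C
Reagents that add atoms: none
Why: sp3–sp2 Suzuki–Miyaura coupling; benzylic chlorides add readily to zerovalent palladium, no β-hydrogen is present, and the 3-furylboronic acid is far less prone to protodeboronation than its 2-isomer. Phosphate in toluene avoids hydrolysis of the chloride.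

Step 8
Reactants: 10 6-(benzyloxy)-5-methoxy-2-(trimethylsilyl)pyridin-3-yl trifluoromethanesulfonate; 14 3-[4-(benzyloxy)-3-methoxybenzyl]furan
Product: 16 2-(benzyloxy)-7-[4-(benzyloxy)-3-methoxybenzyl]-3-methoxy-5,8-epoxy-5,8-dihydroquinoline (racemic; the 5S,8R enantiomer is drawn), via 2,3-pyridyne 15 (not isolated)
Conditions: CsF (3 equiv), 14 (3 equiv, surplus recovered), dry MeCN, 0 °C → rt
Reagents that add atoms: none
Why: Fluoride attacks the C2 silicon of 10 and the incipient 2-pyridyl anion expels the vicinal triflate, the usual fluoride-induced 1,2-elimination of ortho-silylaryl triflates, which releases the 2,3-pyridyne 15 without strong base. Pyridyne 15 is captured by the diene of 14 in a concerted but asynchronous [4+2] cycloaddition; Diels–Alder trapping of 2,3-pyridynes by furans is the closest known reaction type. The two new bonds, C8–C8a and C4a–C5, close the six-membered carbocycle C4a–C5–C6–C7–C8–C8a by intermolecular suprafacial addition across furan C2 and C5, and the same two bonds close the five-membered ring O–C5–C4a–C8a–C8 of the 7-oxanorbornadiene. C5 and C8 become stereocentres whose relative configuration is dictated by the one-atom oxygen bridge (only the cis-bridged arrangement is possible); no chiral element is present, so 16 is racemic, which is harmless because step 9 removes both centres. The selectivity needed is orientational: furan C2, the α-carbon next to the benzyl-bearing C3, must bond to the pyridyne carbon next to nitrogen. Two effects point this way: nucleophiles add to 2,3-pyridynes at C2, so that carbon leads bond formation, and the furan α-carbon beside the alkyl group is the more nucleophilic one because the charge developing on C3 is stabilised by the substituent; the nitrogen flank of 15 is also the less crowded one. The bias is expected to be moderate, so the regioisomeric adduct has to be removed by chromatography here or after step 9. An excess of the shorter-made partner 14 and slow release of 15 by sparingly soluble CsF keep fluoride addition and self-reaction of 15 in check.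

Step 9
Reactants: 16 2-(benzyloxy)-7-[4-(benzyloxy)-3-methoxybenzyl]-3-methoxy-5,8-epoxy-5,8-dihydroquinoline
Product: 17 2-(benzyloxy)-7-[4-(benzyloxy)-3-methoxybenzyl]-3-methoxyquinolin-8-ol
Conditions: p-TsOH·H2O (20 mol %), CH2Cl2, 0 °C → rt
Reagents that add atoms: none
Why: Acid-catalysed isomerisation of a 1,4-epoxy-1,4-dihydroarene to a phenol. After protonation of the bridge oxygen, C5–O breaks and C8–O does not: the C5 cation is allylic with its far end on the benzyl-bearing C7, is conjugated through C4a with the para 2-benzyloxy donor and puts no charge on nitrogen, whereas a C8 cation would be a 2-pyridylmethyl cation with the C7 substituent on the nodal central carbon of the allyl system. The ring-opened cation is the arenium ion of 17 protonated at C8 and rearomatises by loss of that proton (or by a 1,2-hydride shift to C7 and enolisation), so the bridge oxygen ends on C8 and both stereocentres vanish.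

Step 10
Reactants: 17 2-(benzyloxy)-7-[4-(benzyloxy)-3-methoxybenzyl]-3-methoxyquinolin-8-ol
Product: 19 sodium 2-(benzyloxy)-7-[4-(benzyloxy)-3-methoxybenzyl]-3-methoxyquinolin-8-yl sulfate, via pyridinium sulfate salt 18 (not isolated)
Conditions: SO3·pyridine, pyridine, 50 °C; then aq. NaHCO3
Reagents that add atoms: sulfur trioxide–pyridine complex, [O-]S(=O)(=O)[n+]1ccccc1; sodium hydrogencarbonate, [Na+].OC([O-])=O
Why: O-sulfation of a phenol with a sulfur trioxide–amine complex; 17 has a single free hydroxyl, so no chemoselectivity is required. The exchange to the sodium salt removes pyridine, which would poison the palladium surface in the following benzyl ether hydrogenolysis.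

Step 11
Reactants: 19 sodium 2-(benzyloxy)-7-[4-(benzyloxy)-3-methoxybenzyl]-3-methoxyquinolin-8-yl sulfate
Product: 21 scolopendrine, via scolopendrine sodium salt 20 (not isolated)
Conditions: H2 (1 atm), Pd/C (10 wt %), MeOH/THF, rt; filter; then 1 M HCl (1.0 equiv), 0 °C, C18 desalting, lyophilise
Reagents that add atoms: none
Why: Heterogeneous hydrogenolysis cleaves both O-benzyl bonds; the liberated 2-hydroxyquinoline tautomerises to the lactam, and the guaiacol hydroxyl appears only after sulfation is finished. Aryl sulfate monoester anions, the diarylmethane CH2 and the quinolone ring are inert at atmospheric pressure, and one equivalent of cold mineral acid converts 20 into the free hydrogen sulfate.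

## Compound list

1 | 5-bromo-2-chloro-3-methoxypyridine | COc1cc(Br)cnc1Cl | starting material
2 | 2-(benzyloxy)-5-bromo-3-methoxypyridine | COc1cc(Br)cnc1OCc1ccccc1 | intermediate
3 | [6-(benzyloxy)-5-methoxypyridin-3-yl]lithium | COc1cc([Li])cnc1OCc1ccccc1 | intermediate
4 | lithium [6-(benzyloxy)-5-methoxypyridin-3-yl]tri(propan-2-yloxy)borate | [Li+].COc1cc(cnc1OCc1ccccc1)[B-](OC(C)C)(OC(C)C)OC(C)C | intermediate
5 | 6-(benzyloxy)-5-methoxypyridin-3-ol | COc1cc(O)cnc1OCc1ccccc1 | intermediate
6 | 6-(benzyloxy)-2-bromo-5-methoxypyridin-3-ol | COc1cc(O)c(Br)nc1OCc1ccccc1 | intermediate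
7 | 2-(benzyloxy)-6-bromo-3-methoxy-5-[(trimethylsilyl)oxy]pyridine | COc1cc(O[Si](C)(C)C)c(Br)nc1OCc1ccccc1 | intermediate
8 | {6-(benzyloxy)-5-methoxy-3-[(trimethylsilyl)oxy]pyridin-2-yl}lithium | COc1cc(O[Si](C)(C)C)c([Li])nc1OCc1ccccc1 | intermediate
9 | lithium 6-(benzyloxy)-5-methoxy-2-(trimethylsilyl)pyridin-3-olate | [Li+].COc1cc([O-])c([Si](C)(C)C)nc1OCc1ccccc1 | intermediate
10 | 6-(benzyloxy)-5-methoxy-2-(trimethylsilyl)pyridin-3-yl trifluoromethanesulfonate | COc1cc(OS(=O)(=O)C(F)(F)F)c([Si](C)(C)C)nc1OCc1ccccc1 | intermediate
11 | [4-(benzyloxy)-3-methoxyphenyl]methanol | COc1cc(CO)ccc1OCc1ccccc1 | starting material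
12 | 1-(benzyloxy)-4-(chloromethyl)-2-methoxybenzene | COc1cc(CCl)ccc1OCc1ccccc1 | intermediate
13 | furan-3-ylboronic acid | OB(O)c1ccoc1 | starting material
14 | 3-[4-(benzyloxy)-3-methoxybenzyl]furan | COc1cc(Cc2ccoc2)ccc1OCc1ccccc1 | intermediate
15 | 6-(benzyloxy)-5-methoxy-2,3-didehydropyridine (2,3-pyridyne) | COC1=CC#CN=C1OCc1ccccc1 | intermediate
16 | 2-(benzyloxy)-7-[4-(benzyloxy)-3-methoxybenzyl]-3-methoxy-5,8-epoxy-5,8-dihydroquinoline (racemic, 5S,8R drawn) | COc1cc2c(nc1OCc1ccccc1)[C@@H]1O[C@H]2C=C1Cc1ccc(OCc2ccccc2)c(OC)c1 | intermediate
17 | 2-(benzyloxy)-7-[4-(benzyloxy)-3-methoxybenzyl]-3-methoxyquinolin-8-ol | COc1cc2ccc(Cc3ccc(OCc4ccccc4)c(OC)c3)c(O)c2nc1OCc1ccccc1 | intermediate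
18 | pyridinium 2-(benzyloxy)-7-[4-(benzyloxy)-3-methoxybenzyl]-3-methoxyquinolin-8-yl sulfate | c1cc[nH+]cc1.COc1cc2ccc(Cc3ccc(OCc4ccccc4)c(OC)c3)c(OS(=O)(=O)[O-])c2nc1OCc1ccccc1 | intermediate
19 | sodium 2-(benzyloxy)-7-[4-(benzyloxy)-3-methoxybenzyl]-3-methoxyquinolin-8-yl sulfate | [Na+].COc1cc2ccc(Cc3ccc(OCc4ccccc4)c(OC)c3)c(OS(=O)(=O)[O-])c2nc1OCc1ccccc1 | intermediate
20 | sodium 7-(4-hydroxy-3-methoxybenzyl)-3-methoxy-2-oxo-1,2-dihydroquinolin-8-yl sulfate | [Na+].COc1cc(Cc2ccc3cc(OC)c(=O)[nH]c3c2OS(=O)(=O)[O-])ccc1O | intermediate
21 | scolopendrine, 7-(4-hydroxy-3-methoxybenzyl)-3-methoxy-2-oxo-1,2-dihydroquinolin-8-yl hydrogen sulfate | COc1cc(Cc2ccc3cc(OC)c(=O)[nH]c3c2OS(=O)(=O)O)ccc1O | target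

## Step count and least certain steps

Total step count: 11. The pyridine branch is steps 1–5, the furan branch steps 6–7, and the common part steps 8–11.
Longest linear sequence: 9 steps (1 → 2 → 5 → 6 → 7 → 10 → 16 → 17 → 19 → 21).

**Step 8 (key step).**
- The most likely failure is weak orientational control. The polarisation of the pyridyne and the difference between the two furan α-carbons are both modest, and the directing benzyl group is one atom removed from the bond-forming carbon.
- A second weakness is that the diene is not the solvent, so fluoride addition, self-reaction of the pyridyne, and protonation of the C2 carbanion before triflate loss can take material.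
- Fallback: setting out from 10, the pyridyne 15 would be trapped with unsubstituted furan as co-solvent (CsF, MeCN/furan). A symmetrical diene has no orientation problem, and its large excess outruns the side reactions.
- This gives 2-(benzyloxy)-3-methoxy-5,8-epoxy-5,8-dihydroquinoline F1. Acid isomerisation as in step 9 gives 2-(benzyloxy)-3-methoxyquinolin-8-ol F2, where the choice of the C–O bond rests on the pyridine ring alone.
- Amine-mediated ortho-selective bromination (NBS, cat. i-Pr2NH, CH2Cl2) gives 2-(benzyloxy)-7-bromo-3-methoxyquinolin-8-ol F3.
- Chloride 12 is converted with Zn dust and LiCl in THF into [4-(benzyloxy)-3-methoxybenzyl]zinc chloride F4. Negishi coupling of F3 with slowly added F4 (Pd(OAc)2, SPhos, THF) comes back to the route at 17.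

**Step 5.**
- The butyllithium may attack silicon instead of bromine.
- More seriously, the C2–Si bond may be lost by protodesilylation during work-up or chromatography, because silyl groups next to a pyridine nitrogen are hydrolytically labile.
- Fallback: setting out from 6, direct triflation (Tf2O, pyridine, CH2Cl2, 0 °C) gives 6-(benzyloxy)-2-bromo-5-methoxypyridin-3-yl trifluoromethanesulfonate F5, which has no C–Si bond.
- Adding n-BuLi at −78 °C to F5 and 14 in toluene triggers bromine–lithium exchange to {6-(benzyloxy)-5-methoxy-3-[(trifluoromethylsulfonyl)oxy]pyridin-2-yl}lithium F6. This species loses triflate to give the same pyridyne 15, and the route is rejoined at 16.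

**Step 9.**
- Part of the material may open by cleavage of the other bridge C–O bond, because the C3 methoxy group lends some stabilisation to that pathway.
- The acid may strip the imidate-type benzyl group from C2.
- The cation may alkylate an electron-rich arene before it rearomatises.
- Fallback: setting out from 16, nickel-catalysed hydroalumination (Ni(cod)2 cat., i-Bu2AlH, toluene, rt) places aluminium on the less hindered C6 and hydrogen on the exo face of C7. β-Elimination of the C5 alkoxide then opens the bridge to trans-2-(benzyloxy)-7-[4-(benzyloxy)-3-methoxybenzyl]-3-methoxy-7,8-dihydroquinolin-8-ol F7.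
- In this sequence the regiochemistry is set by the substitution of the alkene and not by cation stabilities, and no acid is present.
- Oxidation of the C8 carbinol with Dess–Martin periodinane gives 2-(benzyloxy)-7-[4-(benzyloxy)-3-methoxybenzyl]-3-methoxyquinolin-8(7H)-one F8, which enolises to 17.

**Step 10.**
- The hydroxyl is hindered by the C7 benzyl group and hydrogen-bonded to the ring nitrogen, so sulfation may stay incomplete.
- The ionic product is hard to separate from unreacted phenol without partial hydrolysis.
- Fallback: setting out from 17, a protected sulfate is introduced with 2,2,2-trichloroethyl chlorosulfate (Et3N, DMAP, THF). This gives 2-(benzyloxy)-7-[4-(benzyloxy)-3-methoxybenzyl]-3-methoxyquinolin-8-yl 2,2,2-trichloroethyl sulfate F9, a neutral diester that can be chromatographed on silica.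
- Reductive removal of the trichloroethyl group (Zn, HCO2NH4, MeOH, rt), which leaves benzyl ethers alone, gives ammonium 2-(benzyloxy)-7-[4-(benzyloxy)-3-methoxybenzyl]-3-methoxyquinolin-8-yl sulfate F10. Treatment with aqueous NaHCO3 and evaporation exchanges the cation and comes back to the route at 19.

## Further compounds

F1 | step 8 | 2-(benzyloxy)-3-methoxy-5,8-epoxy-5,8-dihydroquinoline (racemic, 5S,8R drawn) | COc1cc2c(nc1OCc1ccccc1)[C@@H]1O[C@H]2C=C1
F2 | step 8 | 2-(benzyloxy)-3-methoxyquinolin-8-ol | COc1cc2cccc(O)c2nc1OCc1ccccc1
F3 | step 8 | 2-(benzyloxy)-7-bromo-3-methoxyquinolin-8-ol | COc1cc2ccc(Br)c(O)c2nc1OCc1ccccc1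
F4 | step 8 | [4-(benzyloxy)-3-methoxybenzyl]zinc chloride | COc1cc(C[Zn]Cl)ccc1OCc1ccccc1
F5 | step 5 | 6-(benzyloxy)-2-bromo-5-methoxypyridin-3-yl trifluoromethanesulfonate | COc1cc(OS(=O)(=O)C(F)(F)F)c(Br)nc1OCc1ccccc1
F6 | step 5 | {6-(benzyloxy)-5-methoxy-3-[(trifluoromethylsulfonyl)oxy]pyridin-2-yl}lithium | COc1cc(OS(=O)(=O)C(F)(F)F)c([Li])nc1OCc1ccccc1
F7 | step 9 | trans-2-(benzyloxy)-7-[4-(benzyloxy)-3-methoxybenzyl]-3-methoxy-7,8-dihydroquinolin-8-ol (racemic, 7S,8R drawn) | COc1cc2c(nc1OCc1ccccc1)[C@H](O)[C@@H](Cc1ccc(OCc3ccccc3)c(OC)c1)C=C2
F8 | step 9 | 2-(benzyloxy)-7-[4-(benzyloxy)-3-methoxybenzyl]-3-methoxyquinolin-8(7H)-one (racemic, 7S drawn) | COc1cc2c(nc1OCc1ccccc1)C(=O)[C@@H](Cc1ccc(OCc3ccccc3)c(OC)c1)C=C2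
F9 | step 10 | 2-(benzyloxy)-7-[4-(benzyloxy)-3-methoxybenzyl]-3-methoxyquinolin-8-yl 2,2,2-trichloroethyl sulfate | COc1cc2ccc(Cc3ccc(OCc4ccccc4)c(OC)c3)c(OS(=O)(=O)OCC(Cl)(Cl)Cl)c2nc1OCc1ccccc1
F10 | step 10 | ammonium 2-(benzyloxy)-7-[4-(benzyloxy)-3-methoxybenzyl]-3-methoxyquinolin-8-yl sulfate | [NH4+].COc1cc2ccc(Cc3ccc(OCc4ccccc4)c(OC)c3)c(OS(=O)(=O)[O-])c2nc1OCc1ccccc1
A1 | alternative 1 | 7-[4-(benzyloxy)-3-methoxybenzyl]-3,3-dimethoxy-8-(pivaloyloxy)-3,4-dihydroquinolin-2(1H)-one | CC(C)(C)C(=O)Oc1c(Cc2ccc(OCc3ccccc3)c(OC)c2)ccc2c1NC(=O)C(OC)(OC)C2
A2 | alternative 1 | (Z)-6-[4-(benzyloxy)-3-methoxybenzyl]-2,2-dimethoxy-7-(pivaloyloxy)indan-1-one oxime (hydroxyl anti to the aryl carbon) | CC(C)(C)C(=O)Oc1c(Cc2ccc(OCc3ccccc3)c(OC)c2)ccc2c1/C(=N/O)C(OC)(OC)C2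
A3 | alternative 2 | 7-[4-(benzyloxy)-3-methoxybenzyl]-3-bromo-8-(methoxymethoxy)quinoline | COCOc1c(Cc2ccc(OCc3ccccc3)c(OC)c2)ccc2cc(Br)cnc12
A4 | alternative 2 | 6-[4-(benzyloxy)-3-methoxybenzyl]-7-(methoxymethoxy)-1H-indole | COCOc1c(Cc2ccc(OCc3ccccc3)c(OC)c2)ccc2cc[nH]c12
A5 | alternative 2 | dibromocarbene | Br[C]Br
A6 | alternative 3 | 7-[4-(benzyloxy)-3-methoxybenzyl]-1,3-dimethoxy-8-(methoxymethoxy)quinolin-2(1H)-one | COCOc1c(Cc2ccc(OCc3ccccc3)c(OC)c2)ccc2cc(OC)c(=O)n(OC)c12
A7 | alternative 3 | N,2-dimethoxyprop-2-enamide | C=C(OC)C(=O)NOC
A8 | alternative 3 | 4-[4-(benzyloxy)-3-methoxybenzyl]-3-(methoxymethoxy)-1,2-didehydrobenzene | COCOC1=C(Cc2ccc(OCc3ccccc3)c(OC)c2)C=CC#C1
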